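**Strategy**

The target is a 3,3''-linked biflavanone whose only epimerisable centres, C3 and C3'', each lie next to a fixed anisyl-bearing C2 or C2'' in ring C. The route therefore disconnects both C4/C4'' carbonyl oxygens back to a C4=C3–C3''=C4'' diene. One double hydroboration–oxidation of a (2S,2''S)-3,3''-bi(2-aryl-2H-chromene) puts hydrogen on C3/C3'' and oxygen on C4/C4'' from the face opposite each C2 aryl group, setting four stereocentres at the non-enolisable carbinol level. The diene, with ring A phenols as benzyl ethers and the 7''-methoxy group in place, arises by tandem dienyne metathesis of an (S,S)-but-2-yne-1,4-diyl bis(2-vinylaryl) ether.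

Key step: step 11

Remark on descriptors: in diene 16 the sp2 carbons C3/C3'' outrank the anisyl carbon, so C2/C2'' are named S there, although the spatial arrangement is the one named R in 18–20. For the same reason 18 is 3S,3''S and 19–20 are 3R,3''R with no change in space.

Assumption: (R,R)-ProPhenol is taken to deliver the alkynylzinc to the Re face of 4-methoxybenzaldehyde (S carbinol). If the sense proves opposite, the (S,S) ligand is used in steps 4 and 7; the configuration of 10 is to be checked by Mosher ester analysis.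

**Route**

Step 1
Reactants: 1 2,6-difluoro-4-methoxybenzaldehyde; 2 benzyl alcohol
Product: 3 2-(benzyloxy)-6-fluoro-4-methoxybenzaldehyde
Conditions: BnOH (1.05 equiv), NaH (1.05 equiv), THF, 0 °C → rt
Reagents that add atoms: none
Why: Nucleophilic aromatic substitution of one of two equivalent ortho fluorides activated by the formyl group, so no regiochemical question arises, and the new alkoxy group deactivates the ring against a second substitution.

Step 2
Reactants: 4 2,6-difluoro-4-hydroxybenzaldehyde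
Product: 5 4-(benzyloxy)-2,6-difluorobenzaldehyde
Conditions: BnBr, K2CO3, DMF, rt
Reagents that add atoms: benzyl bromide, BrCc1ccccc1
Why: Williamson etherification of an acidic, formyl-conjugated phenol, whose weakly nucleophilic phenoxide should not displace ring fluoride at room temperature.

Step 3
Reactants: 5 4-(benzyloxy)-2,6-difluorobenzaldehyde; 2 benzyl alcohol
Product: 6 2,4-bis(benzyloxy)-6-fluorobenzaldehyde
Conditions: BnOH (1.05 equiv), NaH (1.05 equiv), THF, 0 °C → rt
Reagents that add atoms: none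
Why: Nucleophilic aromatic substitution of one of two equivalent ortho fluorides, as in step 1, which should stop after one exchange because the product is less electrophilic.

Step 4
Reactants: 7 4-methoxybenzaldehyde; 8 ethynyltrimethylsilane
Product: 10 (R)-1-(4-methoxyphenyl)prop-2-yn-1-ol, via silylated alkynol 9 (not isolated)
Conditions: Me2Zn, (R,R)-ProPhenol (10 mol %), Ph3PO (20 mol %), toluene, 4 °C; then K2CO3, MeOH, rt
Reagents that add atoms: none
Why: Zinc–ProPhenol-catalysed asymmetric alkynylation of an aryl aldehyde sets the future C2'' by catalyst-controlled Re-face delivery of the alkynylzinc, and carbonate in methanol then removes the silyl group without touching the carbinol.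

Step 5
Reactants: 10 (R)-1-(4-methoxyphenyl)prop-2-yn-1-ol; 3 2-(benzyloxy)-6-fluoro-4-methoxybenzaldehyde
Product: 11 2-(benzyloxy)-4-methoxy-6-{[(1R)-1-(4-methoxyphenyl)prop-2-yn-1-yl]oxy}benzaldehyde
Conditions: NaH (1.0 equiv), 3 (1.3 equiv), THF–DMF, 0 °C → rt
Reagents that add atoms: none
Why: Nucleophilic aromatic substitution by the sodium alkoxide forms the aryl–O bond and leaves the carbinol C–O bond intact, so the configuration is retained, and using the alkoxide as limiting reagent leaves no strong base beside the propargylic ether.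

Step 6
Reactants: 11 2-(benzyloxy)-4-methoxy-6-{[(1R)-1-(4-methoxyphenyl)prop-2-yn-1-yl]oxy}benzaldehyde
Product: 12 1-(benzyloxy)-2-ethenyl-5-methoxy-3-{[(1R)-1-(4-methoxyphenyl)prop-2-yn-1-yl]oxy}benzene
Conditions: Ph3PCH3Br, KOtBu, THF, 0 °C
Reagents that add atoms: methyltriphenylphosphonium bromide, C[P+](c1ccccc1)(c1ccccc1)c1ccccc1.[Br-]
Why: Wittig methylenation of the aryl aldehyde with a preformed ylide, which is too weak a base to deprotonate the propargylic C–H or the terminal alkyne at 0 °C.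

Step 7
Reactants: 12 1-(benzyloxy)-2-ethenyl-5-methoxy-3-{[(1R)-1-(4-methoxyphenyl)prop-2-yn-1-yl]oxy}benzene; 7 4-methoxybenzaldehyde
Product: 13 (1S,4S)-4-[3-(benzyloxy)-2-ethenyl-5-methoxyphenoxy]-1,4-bis(4-methoxyphenyl)but-2-yn-1-ol
Conditions: Me2Zn, 7 (2 equiv), (R,R)-ProPhenol (20 mol %), Ph3PO (40 mol %), toluene, 4 °C → rt
Reagents that add atoms: none
Why: A second zinc–ProPhenol asymmetric alkynylation, with the alkynylzinc made from 12 and Me2Zn, sets the future C2 by Re-face addition under catalyst control, the existing centre four atoms away across the alkyne having no influence.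

Step 8
Reactants: 13 (1S,4S)-4-[3-(benzyloxy)-2-ethenyl-5-methoxyphenoxy]-1,4-bis(4-methoxyphenyl)but-2-yn-1-ol; 6 2,4-bis(benzyloxy)-6-fluorobenzaldehyde
Product: 14 2,4-bis(benzyloxy)-6-{[(1S,4S)-4-[3-(benzyloxy)-2-ethenyl-5-methoxyphenoxy]-1,4-bis(4-methoxyphenyl)but-2-yn-1-yl]oxy}benzaldehyde
Conditions: NaH (1.0 equiv), 6 (1.5 equiv), THF–DMF, 0 °C → rt
Reagents that add atoms: none
Why: Nucleophilic aromatic substitution of the formyl-activated fluoride by the secondary alkoxide, again with retention because only the aryl–O bond is made.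

Step 9
Reactants: 14 2,4-bis(benzyloxy)-6-{[(1S,4S)-4-[3-(benzyloxy)-2-ethenyl-5-methoxyphenoxy]-1,4-bis(4-methoxyphenyl)but-2-yn-1-yl]oxy}benzaldehyde
Product: 15 (1S,4S)-1-[3,5-bis(benzyloxy)-2-ethenylphenoxy]-4-[3-(benzyloxy)-2-ethenyl-5-methoxyphenoxy]-1,4-bis(4-methoxyphenyl)but-2-yne
Conditions: Ph3PCH3Br, KOtBu, THF, 0 °C
Reagents that add atoms: methyltriphenylphosphonium bromide, C[P+](c1ccccc1)(c1ccccc1)c1ccccc1.[Br-]
Why: Wittig methylenation as in step 6 completes the dienyne without affecting the two propargylic ether centres.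

Step 10
Reactants: 15 (1S,4S)-1-[3,5-bis(benzyloxy)-2-ethenylphenoxy]-4-[3-(benzyloxy)-2-ethenyl-5-methoxyphenoxy]-1,4-bis(4-methoxyphenyl)but-2-yne
Product: 16 (2S,2''S)-5,5'',7-tris(benzyloxy)-7''-methoxy-2,2''-bis(4-methoxyphenyl)-2H,2''H-3,3''-bichromene
Conditions: second-generation Grubbs catalyst RuCl2(H2IMes)(PCy3)(=CHPh) (10 mol %), CH2Cl2 (5 mM), 40 °C, dark
Reagents that add atoms: none
Why: Tandem ring-closing dienyne metathesis, in which a ruthenium benzylidene formed at one styrene adds to the near alkyne carbon to close one ring C (C4=C3) and the resulting C3''-vinylcarbene closes the second ring C with the other styrene (C3''=C4'') with loss of ethylene, the two ether stereocentres being spectators and the mild temperature and darkness guarding against electrocyclic ring opening at C2.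

Step 11
Reactants: 16 (2S,2''S)-5,5'',7-tris(benzyloxy)-7''-methoxy-2,2''-bis(4-methoxyphenyl)-2H,2''H-3,3''-bichromene
Product: 18 (2R,3S,4S,2''R,3''S,4''S)-5,5'',7-tris(benzyloxy)-7''-methoxy-2,2''-bis(4-methoxyphenyl)-3,3''-bichromane-4,4''-diol, via bis(boranyl) adduct 17 (not isolated)
Conditions: BH3·THF (6 equiv), THF, 0 °C → rt; then 3 M NaOH, 30% H2O2, 0 °C → rt; Et3N-washed silica
Reagents that add atoms: hydrogen peroxide, OO
Why: BH3 adds across C3=C4 and C3''=C4'' by concerted four-centre syn addition, boron going to the CH carbons C4/C4'' and hydrogen to the fully substituted C3/C3'', and alkaline peroxide then replaces each C–B bond by C–O with retention (1,2-shift from boron to oxygen). The closest known reaction type is the hydroboration–oxidation of 3-substituted 2H-chromenes and 1-arylcycloalkenes, which gives the trans 4-ol anti to a neighbouring ring substituent; no ring is closed. C3 and C3'' are controlled by C2 and C2'' respectively: A(1,2) strain with the C3 substituent holds each anisyl group pseudo-axial over one face of ring C, so hydrogen arrives on the opposite face and the C3–C3'' bond ends up cis to the aryl group, while C4 and C4'' follow from the syn addition (OH cis to H3, trans to the C3–C3'' bond). The step needs boron at C4 and not C3 despite donation from the trioxygenated ring A, and this is secured by the steric difference between a CH terminus and a carbon bearing two ring substituents, and by C4/C4'' being the ends of the diene. Should a monoalkylborane bridge C4 and C4'', only the trans-anti-trans-fused borolane is accessible, which is the same diastereomer, and the small borane reacts at 0 °C, where the thermally ring-opening chromene C2 centres are safe.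

Step 12
Reactants: 18 (2R,3S,4S,2''R,3''S,4''S)-5,5'',7-tris(benzyloxy)-7''-methoxy-2,2''-bis(4-methoxyphenyl)-3,3''-bichromane-4,4''-diol
Product: 19 (2R,3R,2''R,3''R)-5,5'',7-tris(benzyloxy)-7''-methoxy-2,2''-bis(4-methoxyphenyl)-3,3''-bichromane-4,4''-dione
Conditions: Dess–Martin periodinane (3 equiv), NaHCO3, CH2Cl2, 0 °C → rt
Reagents that add atoms: none
Why: Dess–Martin oxidation of both benzylic carbinols under bicarbonate buffer is neither basic enough to enolise C3/C3'' of the 2,3-cis ketone nor acidic enough to ionise the electron-rich C4 carbinols (which would otherwise bridge C4 and C4'' as a cyclic ether).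

Step 13
Reactants: 19 (2R,3R,2''R,3''R)-5,5'',7-tris(benzyloxy)-7''-methoxy-2,2''-bis(4-methoxyphenyl)-3,3''-bichromane-4,4''-dione
Product: 20 (2R,3R,2''R,3''R)-5,5'',7-trihydroxy-7''-methoxy-2,2''-bis(4-methoxyphenyl)-3,3''-bichromane-4,4''-dione (CNP0184936.2)
Conditions: H2 (1 atm), 10% Pd/C, EtOAc–THF, rt
Reagents that add atoms: none
Why: Neutral hydrogenolysis of the three benzyl ethers should be faster than cleavage of the ring C benzylic C2–O bond or ketone reduction and cannot epimerise C3/C3'', the freed 5-hydroxy groups hydrogen-bonding to the C4 carbonyls.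

**Compound list**

1 | 2,6-difluoro-4-methoxybenzaldehyde | COc1cc(F)c(C=O)c(F)c1 | starting material
2 | benzyl alcohol | OCc1ccccc1 | starting material
3 | 2-(benzyloxy)-6-fluoro-4-methoxybenzaldehyde | COc1cc(F)c(C=O)c(OCc2ccccc2)c1 | intermediate
4 | 2,6-difluoro-4-hydroxybenzaldehyde | O=Cc1c(F)cc(O)cc1F | starting material
5 | 4-(benzyloxy)-2,6-difluorobenzaldehyde | O=Cc1c(F)cc(OCc2ccccc2)cc1F | intermediate
6 | 2,4-bis(benzyloxy)-6-fluorobenzaldehyde | O=Cc1c(F)cc(OCc2ccccc2)cc1OCc1ccccc1 | intermediate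
7 | 4-methoxybenzaldehyde | COc1ccc(C=O)cc1 | starting material
8 | ethynyltrimethylsilane | C#C[Si](C)(C)C | starting material
9 | (S)-1-(4-methoxyphenyl)-3-(trimethylsilyl)prop-2-yn-1-ol (not isolated) | C[Si](C)(C)C#C[C@@H](O)c1ccc(OC)cc1 | intermediate
10 | (R)-1-(4-methoxyphenyl)prop-2-yn-1-ol | C#C[C@@H](O)c1ccc(OC)cc1 | intermediate
11 | 2-(benzyloxy)-4-methoxy-6-{[(1R)-1-(4-methoxyphenyl)prop-2-yn-1-yl]oxy}benzaldehyde | C#C[C@@H](Oc1cc(OC)cc(OCc2ccccc2)c1C=O)c1ccc(OC)cc1 | intermediate
12 | 1-(benzyloxy)-2-ethenyl-5-methoxy-3-{[(1R)-1-(4-methoxyphenyl)prop-2-yn-1-yl]oxy}benzene | C#C[C@@H](Oc1cc(OC)cc(OCc2ccccc2)c1C=C)c1ccc(OC)cc1 | intermediate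
13 | (1S,4S)-4-[3-(benzyloxy)-2-ethenyl-5-methoxyphenoxy]-1,4-bis(4-methoxyphenyl)but-2-yn-1-ol | COc1ccc([C@H](O)C#C[C@@H](Oc2cc(OC)cc(OCc3ccccc3)c2C=C)c2ccc(OC)cc2)cc1 | intermediate
14 | 2,4-bis(benzyloxy)-6-{[(1S,4S)-4-[3-(benzyloxy)-2-ethenyl-5-methoxyphenoxy]-1,4-bis(4-methoxyphenyl)but-2-yn-1-yl]oxy}benzaldehyde | COc1ccc([C@H](Oc2cc(OCc3ccccc3)cc(OCc3ccccc3)c2C=O)C#C[C@@H](Oc2cc(OC)cc(OCc3ccccc3)c2C=C)c2ccc(OC)cc2)cc1 | intermediate
15 | (1S,4S)-1-[3,5-bis(benzyloxy)-2-ethenylphenoxy]-4-[3-(benzyloxy)-2-ethenyl-5-methoxyphenoxy]-1,4-bis(4-methoxyphenyl)but-2-yne | COc1ccc([C@H](Oc2cc(OCc3ccccc3)cc(OCc3ccccc3)c2C=C)C#C[C@@H](Oc2cc(OC)cc(OCc3ccccc3)c2C=C)c2ccc(OC)cc2)cc1 | intermediate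
16 | (2S,2''S)-5,5'',7-tris(benzyloxy)-7''-methoxy-2,2''-bis(4-methoxyphenyl)-2H,2''H-3,3''-bichromene | COc1ccc([C@@H]2Oc3cc(OCc4ccccc4)cc(OCc4ccccc4)c3C=C2C2=Cc3c(OCc4ccccc4)cc(OC)cc3O[C@H]2c2ccc(OC)cc2)cc1 | intermediate
17 | C4,C4''-bis(boranyl) adduct of 16, BH2 on C4 and C4'' trans to the C3–C3'' bond, H on C3 and C3'' trans to the anisyl groups (not isolated; a C4–BH–C4'' bridged form would oxidise to the same diol) | COc1ccc([C@@H]2Oc3cc(OCc4ccccc4)cc(OCc4ccccc4)c3[C@@H](B)[C@@H]2[C@H]2[C@H](B)c3c(OCc4ccccc4)cc(OC)cc3O[C@H]2c2ccc(OC)cc2)cc1 | intermediate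
18 | (2R,3S,4S,2''R,3''S,4''S)-5,5'',7-tris(benzyloxy)-7''-methoxy-2,2''-bis(4-methoxyphenyl)-3,3''-bichromane-4,4''-diol (2,3-cis, 3,4-trans in both rings) | COc1ccc([C@@H]2Oc3cc(OCc4ccccc4)cc(OCc4ccccc4)c3[C@@H](O)[C@@H]2[C@H]2[C@H](O)c3c(OCc4ccccc4)cc(OC)cc3O[C@H]2c2ccc(OC)cc2)cc1 | intermediate
19 | (2R,3R,2''R,3''R)-5,5'',7-tris(benzyloxy)-7''-methoxy-2,2''-bis(4-methoxyphenyl)-3,3''-bichromane-4,4''-dione | COc1ccc([C@@H]2Oc3cc(OCc4ccccc4)cc(OCc4ccccc4)c3C(=O)[C@@H]2[C@H]2C(=O)c3c(OCc4ccccc4)cc(OC)cc3O[C@H]2c2ccc(OC)cc2)cc1 | intermediate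
20 | (2R,3R,2''R,3''R)-5,5'',7-trihydroxy-7''-methoxy-2,2''-bis(4-methoxyphenyl)-3,3''-bichromane-4,4''-dione | COc1ccc([C@@H]2Oc3cc(O)cc(O)c3C(=O)[C@@H]2[C@H]2C(=O)c3c(O)cc(OC)cc3O[C@H]2c2ccc(OC)cc2)cc1 | target

**Step count**

Total step count: 13.
Longest linear sequence: 10 steps (7 to 20 through steps 4–13).

**Steps most likely to fail**

1. Step 11. Boron may go partly to C3/C3'' under the electronic pull of ring A (a C3 borane would eliminate across C2–O and open ring C). The second alkene may also react incompletely, or face selection may erode once the first ring is saturated. The fallback sets out from 16 and returns at 19. Both alkenes are hydrogenated with Crabtree's catalyst [Ir(cod)(PCy3)(py)]PF6 under H2 in CH2Cl2, hydrogen again arriving anti to the C2/C2'' aryl groups and the benzyl ethers surviving, to give (2R,3R,2''R,3''R)-5,5'',7-tris(benzyloxy)-7''-methoxy-2,2''-bis(4-methoxyphenyl)-3,3''-bichromane F1. Benzylic oxidation at C4/C4'' with DDQ in wet CH2Cl2, where hydride abstraction is favoured by the trioxygenated ring A, then gives the (2R,3S,2''R,3''S)-configured 4,4''-diol as a mixture of C4/C4'' epimers F2. Buffered Dess–Martin oxidation as in step 12 erases these centres and delivers 19.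

2. Step 8. Substitution by the hindered secondary alkoxide on the doubly alkoxy-deactivated fluoride may be slow. During that time the alkoxide can isomerise the propargylic aryl ether to an allene (loss of C2'') or transfer hydride to the aldehyde. The fallback sets out from 13 and returns at 14. The alkoxide of 13 (NaH, THF, −20 → 0 °C) is reacted with the more electrophilic difluoride 5, giving 4-(benzyloxy)-2-fluoro-6-{[(1S,4S)-4-[3-(benzyloxy)-2-ethenyl-5-methoxyphenoxy]-1,4-bis(4-methoxyphenyl)but-2-yn-1-yl]oxy}benzaldehyde F3. The remaining fluoride is then exchanged with the unhindered sodium benzyloxide (BnOH, NaH, 1.1 equiv, THF–DMF, 0 °C) to give 14.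

3. Step 10. The cascade may stall at the hindered internal alkyne, flanked by two fully substituted ether carbons, or the catalyst may decay before the second ring closes. Forcing it by heat risks electrocyclic ring opening at C2/C2''. The fallback sets out from 15 and returns at 16. The alkyne is first converted intermolecularly with ethylene (1 atm, RuCl2(H2IMes)(PCy3)(=CHPh), CH2Cl2, rt; cross enyne metathesis) into (1S,4S)-1-[3,5-bis(benzyloxy)-2-ethenylphenoxy]-4-[3-(benzyloxy)-2-ethenyl-5-methoxyphenoxy]-1,4-bis(4-methoxyphenyl)-2,3-dimethylidenebutane F4. Two ordinary ring-closing olefin metatheses of its 1,1-disubstituted alkenes with the styrenes then follow, using the second-generation Hoveyda–Grubbs catalyst RuCl2(H2IMes)(=CH–C6H4-2-OiPr) in toluene at 50 °C, to give 16.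

**Further compounds**

F1 | step 11 | (2R,3R,2''R,3''R)-5,5'',7-tris(benzyloxy)-7''-methoxy-2,2''-bis(4-methoxyphenyl)-3,3''-bichromane | COc1ccc([C@@H]2Oc3cc(OCc4ccccc4)cc(OCc4ccccc4)c3C[C@@H]2[C@H]2Cc3c(OCc4ccccc4)cc(OC)cc3O[C@H]2c2ccc(OC)cc2)cc1
F2 | step 11 | (2R,3S,2''R,3''S)-5,5'',7-tris(benzyloxy)-7''-methoxy-2,2''-bis(4-methoxyphenyl)-3,3''-bichromane-4,4''-diol, C4 and C4'' epimers | COc1ccc([C@@H]2Oc3cc(OCc4ccccc4)cc(OCc4ccccc4)c3C(O)[C@@H]2[C@H]2C(O)c3c(OCc4ccccc4)cc(OC)cc3O[C@H]2c2ccc(OC)cc2)cc1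
F3 | step 8 | 4-(benzyloxy)-2-fluoro-6-{[(1S,4S)-4-[3-(benzyloxy)-2-ethenyl-5-methoxyphenoxy]-1,4-bis(4-methoxyphenyl)but-2-yn-1-yl]oxy}benzaldehyde | COc1ccc([C@H](Oc2cc(OCc3ccccc3)cc(F)c2C=O)C#C[C@@H](Oc2cc(OC)cc(OCc3ccccc3)c2C=C)c2ccc(OC)cc2)cc1
F4 | step 10 | (1S,4S)-1-[3,5-bis(benzyloxy)-2-ethenylphenoxy]-4-[3-(benzyloxy)-2-ethenyl-5-methoxyphenoxy]-1,4-bis(4-methoxyphenyl)-2,3-dimethylidenebutane | COc1ccc([C@H](Oc2cc(OCc3ccccc3)cc(OCc3ccccc3)c2C=C)C(=C)C(=C)[C@@H](Oc2cc(OC)cc(OCc3ccccc3)c2C=C)c2ccc(OC)cc2)cc1
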